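## The problem

The target is a linear C25 furanoterpenoid tetronic acid. It has a 4-hydroxy-3-methylbutenolide (ring C) carrying a Z-alkylidene at its C5, a nine-carbon chain C6–C14, a central furan (ring B) and a terminal 3-furyl group (ring A) joined to ring B through one methylene. Ring B atoms are written O1(B), C2(B) to C5(B): C2(B) bears the CH2–ring A arm and C4(B) bears C14.

- **Stereocentre.** The only stereocentre is C7 (S). It is isolated, so nothing else in the molecule can set it. It must be bought or made by auxiliary, and it later sits alpha to an aldehyde, where it can epimerise.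
- **Alkene geometries.** C11=C12 must be E and trisubstituted. C5=C6 must be Z.
- **Sensitive groups.** The two furans and the methylene between them do not tolerate strong acid, electrophilic oxidants or hard Lewis acids. The tetronic acid is acidic and chelating, so it is best unveiled last from its methyl ether.
- **Ring B.** It is 2,4-disubstituted. Substitution or metalation of a furan goes to C2 and C5, so this pattern has to be written into an acyclic precursor.
- **Enabling feature.** The C3(B)=C4(B) bond is flanked by C2(B), an ether CH, and by C5(B), a CH next to O1(B) at aldehyde oxidation level. Cutting that bond leaves two terminal alkenes tethered through a C2(B)–O1(B)–C5(B) acetal. Metathesis can close this tether, and loss of the second acetal alkoxy group then aromatises the ring without a redox step.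

## Retrosynthesis

**28 to 27, 25, then 21 + 23.** The free 4-OH is masked as the methyl ether 27. The C5=C6 bond is then cut through the aldol 25 into aldehyde 21 and methyl 3-methyltetronate 23 (from 22). The neighbouring cut, O1–C5 by lactonisation, would need a stereodefined enynoic acid. The aldol–dehydration uses an aldehyde that the chain synthesis delivers anyway. The precursor 21 is simpler by the whole of ring C. The forward steps must add the C5 anion of 23 faster than the aldehyde enolises, eliminate to the Z-ylidene, and remove the methyl group without acid.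

**21 to 20 to 19.** These are oxidation-level changes at C6. C6 is carried as a tert-butyldiphenylsilyl ether because this group tolerates Grignard, ylide, aqueous base and the trace of acid used to aromatise ring B. The aldehyde is made only immediately before use.

**19 to 17 (key cut).** Ring B is opened across C3(B)=C4(B) and the ethoxy group is restored at C5(B), through dihydrofuran 18. This gives the mixed ethyl allyl acetal 17. Cuts at the C–O bonds of ring B would need a 1,4-dicarbonyl or an enynol, each with its own regio- or stereochemical demands. Here the 2,4-pattern follows from connectivity alone and neither stereocentre of 17 matters. The forward reaction must close only the five-membered ring among three alkenes, and acid must act only after closure.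

**17 to 10 + 16.** The acetal C–O bond to the secondary alkoxy group is cut. This puts ring A into the small carbinol 16 and leaves the chain in the diethyl acetal 10. The forward reaction is an acid-catalysed exchange of one ethoxy group.

**10 to 7 + 8, through 9.** The sp3–sp2 bond C14–C4(B) is cut. Terminal hydroboration of diene 7 gives borane 9, which couples with commercial 2-bromoacrolein diethyl acetal 8. Cutting C13–C14 instead would need an allyl–allyl coupling with SN2/SN2′ ambiguity. The forward reaction needs hydroboration at the vinyl group only and a B-alkyl Suzuki–Miyaura coupling.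

**7 to 6 to 4 + 5.** C13=C14 comes from methylenation of enal 6. C11=C12 is cut by cross-metathesis into terminal alkene 4 and methacrolein 5. This replaces the three steps of an alkene-to-aldehyde-to-Wittig sequence by one, and the E geometry is the thermodynamic outcome for an enal.

**4 to 2 + 3, 2 from 1.** The C8–C9 bond is cut to the silyl ether 2 of commercial (R)-3-bromo-2-methylpropan-1-ol 1 and but-3-enylmagnesium bromide 3. The stereocentre is bought. The coupling occurs at the carbon next to it, so it cannot be scrambled.

**16 to 14 to 11 + 12.** The bond between ring A and its methylene is cut to furan-3-yllithium 13 (from 3-bromofuran 11) and epichlorohydrin 12. The chlorohydrin 14 is homologated by one carbon to the allylic alcohol through epoxide 15. This avoids the unstable 3-furylacetaldehyde.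

**23 to 22.** O-Methylation of 3-methyltetronic acid.

## Roads not taken

**Alternative 1:** The cut is at C12–CH3 and C10–C11. Forward, AlMe3 with Cp2ZrCl2 adds methyl and aluminium syn across the alkyne of 4-(but-3-yn-1-yl)-2-(furan-3-ylmethyl)furan A2. The alkenylalane, activated with n-BuLi, opens oxirane A3 to give the E-homoallylic alcohol A1.
- Merit: the E geometry follows from the syn addition and is more secure than the thermodynamic control that the chosen cross-metathesis relies on. Three components are joined in one flask.
- Weak points: A2 already contains the 2,4-disubstituted ring B, so the hardest problem is moved to an unsolved earlier stage. The Lewis-acidic aluminium and zirconium reagents meet two furans. A1 ends at C9, so the stereocentre must still be attached by a late sp3–sp3 coupling at C8–C9.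
- Comparison: the chosen plan makes the C8–C9 bond first on simple fragments and builds ring B by a pattern-defined closure. It gives up the mechanistic guarantee of alkene geometry in exchange.

**Alternative 2:** The cut is at O1–C5 of ring C. Forward, AgNO3 (monovalent silver) activates the alkyne of the enynoic acid A5, the carboxylate adds 5-exo, and protodemetalation gives the methyl tetronate A4 with the Z-ylidene.
- Merit: the Z geometry follows from anti addition and is better controlled than in an aldol–dehydration. No aldol is run on an epimerisable aldehyde.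
- Weak points: A5 needs a tetrasubstituted enol ether of defined geometry with the carboxyl cis to the alkyne. It also needs a terminal alkyne that would itself come from aldehyde 21 by homologation. The 6-endo closure to a pyranone competes. The demethylation is still required.
- Comparison: this road concerns only the ring C end and is compatible with the chosen ring B construction. A4 is the same compound as 27. The chosen plan offers a three-operation endgame from 21 and the thermodynamic preference for the Z-ylidene. Alternative 2 remains the better answer if that geometry proved poor.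

**Alternative 3:** The cut is at C2(B)–C3(B) and O1(B)–C2(B). Forward, the Z-iodoenol A7 couples with 3-ethynylfuran A8 under PdCl2(PPh3)2 and CuI. AgNO3 then closes ring B through oxygen, and aromatisation gives the silyl ether A6.
- Merit: this also encodes the 2,4-pattern in acyclic connectivity. It attaches ring A and closes ring B in one operation, and it needs neither a carbinol synthesis nor a statistical acetal exchange. On step count for ring B it is equal or slightly shorter.
- Weak points: only the Z isomer of A7 can cyclise, so a trisubstituted iodoalkene of defined geometry carrying the whole chain must be made. A8 is volatile and less accessible. The enynol and its exocyclic-alkene tautomer are sensitive.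
- Comparison: the chosen precursor 17 has no geometry or configuration that matters, its components are commercial or two steps away, and its oxidation level is fixed by the acetal. It gives up the more convergent assembly of alternative 3.

Key step: step 9

Assumption: (R)-3-bromo-2-methylpropan-1-ol, but-3-en-1-ylmagnesium bromide (THF solution) and 3-methyltetronic acid are taken as catalogue materials. The acetal and carbinol stereocentres of 17 are carried as a mixture because both become trigonal.

## Route

Step 1
Reactants: 1 (R)-3-bromo-2-methylpropan-1-ol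
Product: 2 (R)-(3-bromo-2-methylpropoxy)(tert-butyl)diphenylsilane
Conditions: t-BuPh2SiCl, imidazole, DMF, 0 °C → rt
Reagents that add atoms: tert-butyl(chloro)diphenylsilane, CC(C)(C)[Si](Cl)(c1ccccc1)c1ccccc1
Why: Silylation of a primary alcohol with a silyl chloride and imidazole; the bromide and the stereocentre are not involved, and the silyl ether is chosen to survive all steps up to step 10.

Step 2
Reactants: 2 (R)-(3-bromo-2-methylpropoxy)(tert-butyl)diphenylsilane; 3 but-3-en-1-ylmagnesium bromide
Product: 4 tert-butyl{[(2S)-2-methylhept-6-en-1-yl]oxy}diphenylsilane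
Conditions: Li2CuCl4 (3 mol %), NMP, THF, 0 °C → rt
Reagents that add atoms: none
Why: Copper-catalysed sp3–sp3 coupling of a primary alkyl bromide with a primary Grignard reagent (Kochi-type); substitution occurs at CH2Br, so the adjacent stereocentre is untouched and only its descriptor changes.

Step 3
Reactants: 4 tert-butyl{[(2S)-2-methylhept-6-en-1-yl]oxy}diphenylsilane; 5 methacrolein (2-methylprop-2-enal)
Product: 6 (2E,7S)-8-[(tert-butyldiphenylsilyl)oxy]-2,7-dimethyloct-2-enal
Conditions: 5 (5 equiv), RuCl2(=CHPh)(PCy3)(H2IMes) (second-generation Grubbs catalyst, 5 mol %), CH2Cl2, 40 °C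
Reagents that add atoms: none
Why: Olefin cross-metathesis of a terminal alkene with an electron-poor 1,1-disubstituted partner that does not homodimerise; the trisubstituted enal should form with the formyl group trans to the chain (E) under thermodynamic control.

Step 4
Reactants: 6 (2E,7S)-8-[(tert-butyldiphenylsilyl)oxy]-2,7-dimethyloct-2-enal
Product: 7 tert-butyl{[(2S,6E)-2,7-dimethylnona-6,8-dien-1-yl]oxy}diphenylsilane
Conditions: Ph3PCH3Br, KOt-Bu, THF, 0 °C → rt
Reagents that add atoms: methyltriphenylphosphonium bromide, C[P+](c1ccccc1)(c1ccccc1)c1ccccc1.[Br-]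
Why: Wittig methylenation of an enal by 1,2-addition of the non-stabilised ylide; the E-trisubstituted alkene and the remote stereocentre are not affected.

Step 5
Reactants: 7 tert-butyl{[(2S,6E)-2,7-dimethylnona-6,8-dien-1-yl]oxy}diphenylsilane; 8 2-bromoacrolein diethyl acetal (2-bromo-3,3-diethoxyprop-1-ene)
Product: 10 tert-butyl{[(2S,6E)-10-(diethoxymethyl)-2,7-dimethylundeca-6,10-dien-1-yl]oxy}diphenylsilane, via B-alkyl-9-BBN borane 9 (not isolated)
Conditions: 9-BBN, THF, 0 °C → rt; then H2O, Cs2CO3, 8, PdCl2(dppf), AsPh3, DMF, rt
Reagents that add atoms: none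
Why: 9-BBN should add its boron to the unsubstituted terminus of the vinyl group and leave the trisubstituted alkene alone; the alkylborane then undergoes B-alkyl Suzuki–Miyaura coupling with the bromoalkene, and the acetal and silyl ether are stable to aqueous carbonate.

Step 6
Reactants: 11 3-bromofuran; 12 epichlorohydrin (racemic 2-(chloromethyl)oxirane)
Product: 14 1-chloro-3-(furan-3-yl)propan-2-ol (racemic), via furan-3-yllithium 13 (not isolated)
Conditions: n-BuLi, THF, −78 °C; then 12, BF3·OEt2, −78 °C
Reagents that add atoms: none
Why: Bromine–lithium exchange gives the 3-lithiofuran, which keeps its position at −78 °C; BF3-assisted SN2 opening of the oxirane at its unsubstituted carbon gives the chlorohydrin, and a racemate suffices because this carbon becomes C2(B).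

Step 7
Reactants: 14 1-chloro-3-(furan-3-yl)propan-2-ol
Product: 16 1-(furan-3-yl)but-3-en-2-ol (racemic), via 2-(furan-3-ylmethyl)oxirane 15 (not isolated)
Conditions: Me3SI (3.5 equiv), n-BuLi (3.4 equiv), THF, −10 °C → rt
Reagents that add atoms: trimethylsulfonium iodide, C[S+](C)C.[I-]
Why: Excess dimethylsulfonium methylide closes the chlorohydrin to the epoxide and opens it at the terminal carbon; the oxido sulfonium salt is deprotonated again and fragments to the allylic alkoxide and Me2S, which is the known one-carbon homologation of epoxides to allylic alcohols.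

Step 8
Reactants: 10 tert-butyl{[(2S,6E)-10-(diethoxymethyl)-2,7-dimethylundeca-6,10-dien-1-yl]oxy}diphenylsilane; 16 1-(furan-3-yl)but-3-en-2-ol
Product: 17 tert-butyl{[(2S,6E)-10-{ethoxy[(1-(furan-3-yl)but-3-en-2-yl)oxy]methyl}-2,7-dimethylundeca-6,10-dien-1-yl]oxy}diphenylsilane (mixture of diastereomers at the acetal and carbinol carbons)
Conditions: 16 (1.2 equiv), PPTS (cat.), toluene, 5 Å molecular sieves, 40 °C
Reagents that add atoms: none
Why: Acid-catalysed transacetalisation driven by removal of ethanol; about one equivalent of the hindered secondary alcohol should favour single exchange, and because the exchange is reversible, unreacted 10 and doubly exchanged acetal can be returned to the equilibrium.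

Step 9
Reactants: 17 tert-butyl{[(2S,6E)-10-{ethoxy[(1-(furan-3-yl)but-3-en-2-yl)oxy]methyl}-2,7-dimethylundeca-6,10-dien-1-yl]oxy}diphenylsilane
Product: 19 tert-butyl{[(2S,6E)-9-[5-(furan-3-ylmethyl)furan-3-yl]-2,7-dimethylnon-6-en-1-yl]oxy}diphenylsilane, via 2-ethoxy-2,5-dihydrofuran 18 (not isolated)
Conditions: RuCl2(=CHPh)(PCy3)(H2IMes) (second-generation Grubbs catalyst, 5 mol %), CH2Cl2 (0.01 M), 40 °C; then CF3CO2H (cat.), rt
Reagents that add atoms: none
Why: The catalyst should initiate at the monosubstituted vinyl group of 17, and the resulting alkylidene sits five atoms from the 1,1-disubstituted alkene, so cycloaddition and cycloreversion form the C3(B)=C4(B) bond and release ethene to give 18. The closest known reaction type is ring-closing olefin metathesis of a mixed allyl acetal to a 2-alkoxy-2,5-dihydrofuran, followed by acid-promoted loss of alcohol to a furan. Ring B is the only ring closed; it closes as a five-membered ring by metathesis between two terminal alkenes tethered through the C2(B)–O1(B)–C5(B) acetal unit. No stereocentre is created, and the two stereocentres of the tether become trigonal, so all diastereomers of 17 should converge on 19. Once metathesis is complete, a trace of CF3CO2H ionises the ring acetal to an oxocarbenium ion, and loss of the C2(B) proton aromatises the ring with release of ethanol. The step needs chemoselectivity among three alkenes and two furans, and ring size secures it: the trisubstituted C11=C12 alkene could close only a four- or eight-membered ring, and the furan double bonds are aromatic. High dilution suppresses cross-metathesis between vinyl groups, and the acid is added only after closure so that the acyclic acetal is not ionised.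

Step 10
Reactants: 19 tert-butyl{[(2S,6E)-9-[5-(furan-3-ylmethyl)furan-3-yl]-2,7-dimethylnon-6-en-1-yl]oxy}diphenylsilane
Product: 20 (2S,6E)-9-[5-(furan-3-ylmethyl)furan-3-yl]-2,7-dimethylnon-6-en-1-ol
Conditions: n-Bu4NF, THF, rt
Reagents that add atoms: none
Why: Fluoride-induced cleavage of the silyl ether; the furans, the alkene and the stereocentre are inert to fluoride and mild base.

Step 11
Reactants: 20 (2S,6E)-9-[5-(furan-3-ylmethyl)furan-3-yl]-2,7-dimethylnon-6-en-1-ol
Product: 21 (2S,6E)-9-[5-(furan-3-ylmethyl)furan-3-yl]-2,7-dimethylnon-6-enal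
Conditions: Dess–Martin periodinane, NaHCO3, CH2Cl2, 0 °C → rt; used at once
Reagents that add atoms: none
Why: Dess–Martin oxidation under buffered, near-neutral conditions should neither epimerise the alpha-methyl aldehyde nor attack the furans; the aldehyde is not stored.

Step 12
Reactants: 22 3-methyltetronic acid (4-hydroxy-3-methylfuran-2(5H)-one)
Product: 23 4-methoxy-3-methylfuran-2(5H)-one
Conditions: (CH3O)2SO2, K2CO3, acetone, reflux
Reagents that add atoms: dimethyl sulfate, COS(=O)(=O)OC
Why: O-Alkylation of the vinylogous acid with a hard methylating agent gives the vinylogous ester, which protects the acidic OH and makes C5 the site of deprotonation.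

Step 13
Reactants: 23 4-methoxy-3-methylfuran-2(5H)-one; 21 (2S,6E)-9-[5-(furan-3-ylmethyl)furan-3-yl]-2,7-dimethylnon-6-enal
Product: 25 5-{(2S,6E)-9-[5-(furan-3-ylmethyl)furan-3-yl]-1-hydroxy-2,7-dimethylnon-6-en-1-yl}-4-methoxy-3-methylfuran-2(5H)-one (mixture of diastereomers at C5 and C6), via C5-lithiated tetronate 24 (not isolated)
Conditions: 23, LiN(i-Pr)2, THF, −78 °C; then 21, −78 °C; aq. NH4Cl
Reagents that add atoms: none
Why: Deprotonation of the vinylogous ester at C5 gives a dienolate that adds through C5 to the aldehyde (aldol addition) at −78 °C, which should be faster than enolisation of 21; the two new stereocentres need no control because both are removed in step 14.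

Step 14
Reactants: 25 5-{(2S,6E)-9-[5-(furan-3-ylmethyl)furan-3-yl]-1-hydroxy-2,7-dimethylnon-6-en-1-yl}-4-methoxy-3-methylfuran-2(5H)-one
Product: 27 (5Z)-5-{(2S,6E)-9-[5-(furan-3-ylmethyl)furan-3-yl]-2,7-dimethylnon-6-en-1-ylidene}-4-methoxy-3-methylfuran-2(5H)-one, via aldol mesylate 26 (not isolated)
Conditions: CH3SO2Cl, Et3N, CH2Cl2, 0 °C; then DBU, rt
Reagents that add atoms: none
Why: Mesylation followed by E1cB elimination through the stabilised C5 anion; the Z-ylidene, in which the C7 branch points away from the 4-methoxy group, is the less congested isomer and should dominate, and the C7–H is too weakly acidic for DBU to remove.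

Step 15
Reactants: 27 (5Z)-5-{(2S,6E)-9-[5-(furan-3-ylmethyl)furan-3-yl]-2,7-dimethylnon-6-en-1-ylidene}-4-methoxy-3-methylfuran-2(5H)-one
Product: 28 (5Z)-5-{(2S,6E)-9-[5-(furan-3-ylmethyl)furan-3-yl]-2,7-dimethylnon-6-en-1-ylidene}-4-hydroxy-3-methylfuran-2(5H)-one (target)
Conditions: n-PrSH, n-BuLi, HMPA, 0 °C → rt; then dil. HCl, 0 °C
Reagents that add atoms: none
Why: SN2 demethylation of the vinylogous methyl ester by a soft thiolate, with the tetronate anion as leaving group; the basic, non-Lewis-acidic medium spares both furans, and brief cold acidification liberates the tetronic acid.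

## Compound list

1 | (R)-3-bromo-2-methylpropan-1-ol | OC[C@@H](C)CBr | starting material
2 | (R)-(3-bromo-2-methylpropoxy)(tert-butyl)diphenylsilane | CC(C)(C)[Si](c1ccccc1)(c1ccccc1)OC[C@@H](C)CBr | intermediate
3 | but-3-en-1-ylmagnesium bromide | C=CCC[Mg]Br | starting material
4 | tert-butyl{[(2S)-2-methylhept-6-en-1-yl]oxy}diphenylsilane | CC(C)(C)[Si](c1ccccc1)(c1ccccc1)OC[C@@H](C)CCCC=C | intermediate
5 | methacrolein (2-methylprop-2-enal) | CC(=C)C=O | starting material
6 | (2E,7S)-8-[(tert-butyldiphenylsilyl)oxy]-2,7-dimethyloct-2-enal | CC(C)(C)[Si](c1ccccc1)(c1ccccc1)OC[C@@H](C)CCC/C=C(\C)C=O | intermediate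
7 | tert-butyl{[(2S,6E)-2,7-dimethylnona-6,8-dien-1-yl]oxy}diphenylsilane | CC(C)(C)[Si](c1ccccc1)(c1ccccc1)OC[C@@H](C)CCC/C=C(\C)C=C | intermediate
8 | 2-bromoacrolein diethyl acetal (2-bromo-3,3-diethoxyprop-1-ene) | C=C(Br)C(OCC)OCC | starting material
9 | 9-{(3E,8S)-9-[(tert-butyldiphenylsilyl)oxy]-3,8-dimethylnon-3-en-1-yl}-9-borabicyclo[3.3.1]nonane | CC(C)(C)[Si](c1ccccc1)(c1ccccc1)OC[C@@H](C)CCC/C=C(\C)CCB1C2CCCC1CCC2 | intermediate (not isolated)
10 | tert-butyl{[(2S,6E)-10-(diethoxymethyl)-2,7-dimethylundeca-6,10-dien-1-yl]oxy}diphenylsilane | CC(C)(C)[Si](c1ccccc1)(c1ccccc1)OC[C@@H](C)CCC/C=C(\C)CCC(=C)C(OCC)OCC | intermediate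
11 | 3-bromofuran | Brc1ccoc1 | starting material
12 | epichlorohydrin (racemic 2-(chloromethyl)oxirane) | ClCC1CO1 | starting material
13 | furan-3-yllithium | [Li]c1ccoc1 | intermediate (not isolated)
14 | 1-chloro-3-(furan-3-yl)propan-2-ol (racemic) | OC(CCl)Cc1ccoc1 | intermediate
15 | 2-(furan-3-ylmethyl)oxirane (racemic) | C(C1CO1)c1ccoc1 | intermediate (not isolated)
16 | 1-(furan-3-yl)but-3-en-2-ol (racemic) | C=CC(O)Cc1ccoc1 | intermediate
17 | tert-butyl{[(2S,6E)-10-{ethoxy[(1-(furan-3-yl)but-3-en-2-yl)oxy]methyl}-2,7-dimethylundeca-6,10-dien-1-yl]oxy}diphenylsilane (diastereomer mixture) | CC(C)(C)[Si](c1ccccc1)(c1ccccc1)OC[C@@H](C)CCC/C=C(\C)CCC(=C)C(OCC)OC(C=C)Cc1ccoc1 | intermediate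
18 | tert-butyl{[(2S,6E)-9-[2-ethoxy-5-(furan-3-ylmethyl)-2,5-dihydrofuran-3-yl]-2,7-dimethylnon-6-en-1-yl]oxy}diphenylsilane (diastereomer mixture) | CC(C)(C)[Si](c1ccccc1)(c1ccccc1)OC[C@@H](C)CCC/C=C(\C)CCC1=CC(Cc2ccoc2)OC1OCC | intermediate (not isolated)
19 | tert-butyl{[(2S,6E)-9-[5-(furan-3-ylmethyl)furan-3-yl]-2,7-dimethylnon-6-en-1-yl]oxy}diphenylsilane | CC(C)(C)[Si](c1ccccc1)(c1ccccc1)OC[C@@H](C)CCC/C=C(\C)CCc1coc(Cc2ccoc2)c1 | intermediate
20 | (2S,6E)-9-[5-(furan-3-ylmethyl)furan-3-yl]-2,7-dimethylnon-6-en-1-ol | OC[C@@H](C)CCC/C=C(\C)CCc1coc(Cc2ccoc2)c1 | intermediate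
21 | (2S,6E)-9-[5-(furan-3-ylmethyl)furan-3-yl]-2,7-dimethylnon-6-enal | O=C[C@@H](C)CCC/C=C(\C)CCc1coc(Cc2ccoc2)c1 | intermediate
22 | 3-methyltetronic acid (4-hydroxy-3-methylfuran-2(5H)-one) | CC1=C(O)COC1=O | starting material
23 | 4-methoxy-3-methylfuran-2(5H)-one | CC1=C(OC)COC1=O | intermediate
24 | (3-methoxy-4-methyl-5-oxo-2,5-dihydrofuran-2-yl)lithium | CC1=C(OC)C([Li])OC1=O | intermediate (not isolated)
25 | 5-{(2S,6E)-9-[5-(furan-3-ylmethyl)furan-3-yl]-1-hydroxy-2,7-dimethylnon-6-en-1-yl}-4-methoxy-3-methylfuran-2(5H)-one (diastereomer mixture) | CC1=C(OC)C(OC1=O)C(O)[C@@H](C)CCC/C=C(\C)CCc1coc(Cc2ccoc2)c1 | intermediate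
26 | (2S,6E)-9-[5-(furan-3-ylmethyl)furan-3-yl]-1-(3-methoxy-4-methyl-5-oxo-2,5-dihydrofuran-2-yl)-2,7-dimethylnon-6-en-1-yl methanesulfonate (diastereomer mixture) | CC1=C(OC)C(OC1=O)C(OS(C)(=O)=O)[C@@H](C)CCC/C=C(\C)CCc1coc(Cc2ccoc2)c1 | intermediate (not isolated)
27 | (5Z)-5-{(2S,6E)-9-[5-(furan-3-ylmethyl)furan-3-yl]-2,7-dimethylnon-6-en-1-ylidene}-4-methoxy-3-methylfuran-2(5H)-one | CC1=C(OC)/C(=C/[C@@H](C)CCC/C=C(\C)CCc2coc(Cc3ccoc3)c2)OC1=O | intermediate
28 | (5Z)-5-{(2S,6E)-9-[5-(furan-3-ylmethyl)furan-3-yl]-2,7-dimethylnon-6-en-1-ylidene}-4-hydroxy-3-methylfuran-2(5H)-one | CC1=C(O)/C(=C/[C@@H](C)CCC/C=C(\C)CCc2coc(Cc3ccoc3)c2)OC1=O | target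

## Step count and risks

Total: 15 steps. Longest linear sequence: 12 steps (1, 2, 3, 4, 5, 8, 9, 10, 11, 13, 14, 15).

**Step 9 (key step).** Three things may go wrong. The acyclic acetal may ionise before ring closure. Ruthenium hydride species may isomerise the allyl acetal to an enol ether that cannot close. Closure onto the 1,1-disubstituted alkene may be slow, so that vinyl groups cross-couple between molecules.
Fallback: an ester tether replaces the acetal and the oxidation level is adjusted after closure. It sets out from 10. Mild aqueous acid gives (5E,10S)-11-[(tert-butyldiphenylsilyl)oxy]-5,10-dimethyl-2-methylideneundec-5-enal F1. Chlorite oxidation (NaClO2, NaH2PO4, 2-methylbut-2-ene) gives the corresponding 2-methylideneundec-5-enoic acid F2. Carbodiimide esterification with 16 gives the 1-(furan-3-yl)but-3-en-2-yl ester F3. Ring-closing metathesis with the same catalyst in hot toluene closes the same C3(B)=C4(B) bond to 3-[(3E,8S)-9-[(tert-butyldiphenylsilyl)oxy]-3,8-dimethylnon-3-en-1-yl]-5-(furan-3-ylmethyl)furan-2(5H)-one F4. Reduction with i-Bu2AlH at −78 °C to the lactol and dehydration on mild acidic work-up return to the route at 19.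

**Step 8.** The exchange may give a statistical spread of unchanged, singly and doubly exchanged acetal, and the allylic acetal may ionise and decompose on prolonged exposure to acid.
Fallback: stepwise activation and substitution replace the equilibrium. It sets out from 10. Et3SiOTf and 2,4,6-collidine in CH2Cl2 at 0 °C replace one ethoxy group to give 1-[(2S,6E)-10-(1-ethoxy-1-pyridiniomethyl)-type] salt, namely 1-{1-ethoxy-2-methylidene-alkyl}-2,4,6-trimethylpyridinium triflate F5, which is not isolated. Addition of 16 displaces collidine and returns to the route at 17.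

**Step 5.** Hydroboration of the conjugated diene may be incompletely regioselective. The alkylborane may also be lost by beta-hydride elimination or protodeboronation if transmetalation to the hindered, acetal-bearing bromoalkene is slow.
Fallback: the polarity of the C14–C4(B) bond formation is reversed. It sets out from 7. Hydroboration with 9-BBN and oxidative work-up (NaOH, H2O2) give (3E,8S)-9-[(tert-butyldiphenylsilyl)oxy]-3,8-dimethylnon-3-en-1-ol F6. I2, PPh3 and imidazole give tert-butyl{[(2S,6E)-9-iodo-2,7-dimethylnon-6-en-1-yl]oxy}diphenylsilane F7. Bromine–lithium exchange on 8 with n-BuLi at −78 °C gives (3,3-diethoxyprop-1-en-2-yl)lithium F8, which is alkylated by F7 in THF/HMPA. This returns to the route at 10.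

**Step 3.** Alkene 4 may homodimerise, or turnover with the electron-poor 1,1-disubstituted partner may be incomplete, with some loss of E selectivity.
Fallback: the alkene is made by carbonyl olefination. It sets out from 4. Ozonolysis (O3, CH2Cl2, −78 °C; PPh3) gives (5S)-6-[(tert-butyldiphenylsilyl)oxy]-5-methylhexanal F9. Wittig reaction with the stabilised ylide Ph3P=C(CH3)CHO in warm toluene returns to the route at 6.

**Step 13.** The basic lithium dienolate may enolise and epimerise the alpha-methyl aldehyde 21, or the addition may revert.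
Fallback: a Lewis-acid-promoted vinylogous Mukaiyama aldol replaces the lithium aldol. It sets out from 23. t-BuMe2SiOTf and Et3N give tert-butyl[(4-methoxy-3-methylfuran-2-yl)oxy]dimethylsilane F10. Reaction with 21 and BF3·OEt2 in CH2Cl2 at −78 °C, with aqueous work-up, returns to the route at 25.

## Further compounds

F1 | step 9 | (5E,10S)-11-[(tert-butyldiphenylsilyl)oxy]-5,10-dimethyl-2-methylideneundec-5-enal | CC(C)(C)[Si](c1ccccc1)(c1ccccc1)OC[C@@H](C)CCC/C=C(\C)CCC(=C)C=O
F2 | step 9 | (5E,10S)-11-[(tert-butyldiphenylsilyl)oxy]-5,10-dimethyl-2-methylideneundec-5-enoic acid | CC(C)(C)[Si](c1ccccc1)(c1ccccc1)OC[C@@H](C)CCC/C=C(\C)CCC(=C)C(=O)O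
F3 | step 9 | 1-(furan-3-yl)but-3-en-2-yl (5E,10S)-11-[(tert-butyldiphenylsilyl)oxy]-5,10-dimethyl-2-methylideneundec-5-enoate | CC(C)(C)[Si](c1ccccc1)(c1ccccc1)OC[C@@H](C)CCC/C=C(\C)CCC(=C)C(=O)OC(C=C)Cc1ccoc1
F4 | step 9 | 3-[(3E,8S)-9-[(tert-butyldiphenylsilyl)oxy]-3,8-dimethylnon-3-en-1-yl]-5-(furan-3-ylmethyl)furan-2(5H)-one | CC(C)(C)[Si](c1ccccc1)(c1ccccc1)OC[C@@H](C)CCC/C=C(\C)CCC1=CC(Cc2ccoc2)OC1=O
F5 | step 8 | 1-{(5E,10S)-11-[(tert-butyldiphenylsilyl)oxy]-1-ethoxy-5,10-dimethyl-2-methylideneundec-5-en-1-yl}-2,4,6-trimethylpyridinium trifluoromethanesulfonate | CC(C)(C)[Si](c1ccccc1)(c1ccccc1)OC[C@@H](C)CCC/C=C(\C)CCC(=C)C(OCC)[n+]1c(C)cc(C)cc1C.[O-]S(=O)(=O)C(F)(F)F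
F6 | step 5 | (3E,8S)-9-[(tert-butyldiphenylsilyl)oxy]-3,8-dimethylnon-3-en-1-ol | CC(C)(C)[Si](c1ccccc1)(c1ccccc1)OC[C@@H](C)CCC/C=C(\C)CCO
F7 | step 5 | tert-butyl{[(2S,6E)-9-iodo-2,7-dimethylnon-6-en-1-yl]oxy}diphenylsilane | CC(C)(C)[Si](c1ccccc1)(c1ccccc1)OC[C@@H](C)CCC/C=C(\C)CCI
F8 | step 5 | (3,3-diethoxyprop-1-en-2-yl)lithium | [Li]C(=C)C(OCC)OCC
F9 | step 3 | (5S)-6-[(tert-butyldiphenylsilyl)oxy]-5-methylhexanal | O=CCCC[C@H](C)CO[Si](c1ccccc1)(c1ccccc1)C(C)(C)C
F10 | step 13 | tert-butyl[(4-methoxy-3-methylfuran-2-yl)oxy]dimethylsilane | COc1coc(O[Si](C)(C)C(C)(C)C)c1C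
A1 | alternative 1 | (3E)-6-[5-(furan-3-ylmethyl)furan-3-yl]-4-methylhex-3-en-1-ol | OCC/C=C(\C)CCc1coc(Cc2ccoc2)c1
A2 | alternative 1 | 4-(but-3-yn-1-yl)-2-(furan-3-ylmethyl)furan | C#CCCc1coc(Cc2ccoc2)c1
A3 | alternative 1 | oxirane | C1CO1
A4 | alternative 2 | (5Z)-5-{(2S,6E)-9-[5-(furan-3-ylmethyl)furan-3-yl]-2,7-dimethylnon-6-en-1-ylidene}-4-methoxy-3-methylfuran-2(5H)-one | CC1=C(OC)/C(=C/[C@@H](C)CCC/C=C(\C)CCc2coc(Cc3ccoc3)c2)OC1=O
A5 | alternative 2 | (2E,6S,10E)-13-[5-(furan-3-ylmethyl)furan-3-yl]-3-methoxy-2,6,11-trimethyltrideca-2,10-dien-4-ynoic acid | OC(=O)/C(C)=C(/OC)C#C[C@@H](C)CCC/C=C(\C)CCc1coc(Cc2ccoc2)c1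
A6 | alternative 3 | tert-butyl{[(2S,6E)-9-[5-(furan-3-ylmethyl)furan-3-yl]-2,7-dimethylnon-6-en-1-yl]oxy}dimethylsilane | CC(C)(C)[Si](C)(C)OC[C@@H](C)CCC/C=C(\C)CCc1coc(Cc2ccoc2)c1
A7 | alternative 3 | (2Z,5E,10S)-11-[(tert-butyldimethylsilyl)oxy]-2-(iodomethylidene)-5,10-dimethylundec-5-en-1-ol | CC(C)(C)[Si](C)(C)OC[C@@H](C)CCC/C=C(\C)CC/C(CO)=C/I
A8 | alternative 3 | 3-ethynylfuran | C#Cc1ccoc1
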